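**Plan**

- Numbering: tetrahydrofuran O1, C2 (guaiacyl), C3 (bearing the hydroxymethyl carbon C9), C4 (bearing the syringoyl carbonyl carbon C7'), C5. The target is the all-trans (2S,3R,4S) isomer.
- Enabling feature: O1–C5–C4 with C7'=O on C4 is a β-alkoxy ketone, the imprint of an alkoxide adding to an aryl vinyl ketone. C3, between the benzylic C2–O1 and C4 and carrying the single-carbon branch C9, can be the inner carbon of an allyl unit whose vinyl group stands for C9.
- Retrosynthesis: remove both phenol benzyl groups and return C9–OH to a vinyl group; cut O1–C5 and C3–C4 in one (3+2) operation into an aryl vinyl epoxide and an aryl vinyl ketone; cut the epoxide to a 1-arylbutadiene and the enone to an aryl aldehyde plus vinyl Grignard reagent.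
- Forward: two three-step branches (from vanillin and from syringaldehyde) meet in the palladium step, which closes the only ring. The vinyl group is then cut to CHO, reduced to CH2OH, and the benzyl ethers are removed.
- Stereochemistry: C2 comes from a Shi epoxidation and passes through ring formation with its C–O bond untouched. C3 follows from it (net retention at the allyl carbon, trans to the aryl group). C4 is set by equilibration next to the ketone.

Key step: step 7

Remark: the CIP label at C3 is S in the vinyl and formyl compounds and R in the hydroxymethyl compounds because substituent priorities change; the arrangement in space is the same throughout.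
Assumption: the D-fructose-derived ketone gives the (2R,3R) epoxide, the sense established for trans-β-substituted styrenes.
Assumption: the two palladium-bound intermediates of the key step are drawn in the η1-allyl form without phosphine ligands.

**Step 1**
Reactants: 1 vanillin
Product: 2 4-(benzyloxy)-3-methoxybenzaldehyde
Conditions: BnBr, K2CO3, DMF, rt
Reagents that add atoms: benzyl bromide, BrCc1ccccc1
Why: Williamson ether synthesis, in which the phenoxide formed with K2CO3 is alkylated by the benzylic bromide while the aldehyde is inert.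

**Step 2**
Reactants: 2 4-(benzyloxy)-3-methoxybenzaldehyde; 3 diethyl allylphosphonate
Product: 6 (E)-1-[4-(benzyloxy)-3-methoxyphenyl]buta-1,3-diene, via lithiated allylphosphonate 4 (not isolated), via lithium β-oxido phosphonate 5 (not isolated)
Conditions: 3, n-BuLi, THF, −78 °C; then 2, −78 °C; then HMPA, −78 °C → rt
Reagents that add atoms: none
Why: Horner–Wadsworth–Emmons olefination with a lithiated allylic phosphonate, in which α-attack on the aldehyde gives adduct 5 and HMPA-promoted elimination of lithium diethyl phosphate should deliver the conjugated (E)-diene.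

**Step 3**
Reactants: 6 (E)-1-[4-(benzyloxy)-3-methoxyphenyl]buta-1,3-diene
Product: 7 (2R,3R)-2-[4-(benzyloxy)-3-methoxyphenyl]-3-vinyloxirane (trans)
Conditions: 1,2:4,5-di-O-isopropylidene-β-D-erythro-hexo-2,3-diulo-2,6-pyranose (ketone catalyst of the Shi epoxidation, 30 mol%), KHSO5 (as 2KHSO5·KHSO4·K2SO4), K2CO3, Bu4NHSO4, MeCN/CH2(OMe)2, aq. Na2B4O7 buffer, pH 10.5, 0 °C; cold work-up, filtration through Et3N-deactivated silica
Reagents that add atoms: potassium peroxymonosulfate, [K+].[O-]S(=O)(=O)OO
Why: Shi asymmetric epoxidation, in which the chiral dioxirane transfers oxygen through a spiro transition state to the electron-rich trans-disubstituted styrenyl alkene in preference to the terminal vinyl group, the D-fructose-derived ketone setting both epoxide carbons as R while the basic buffer protects the acid-labile p-alkoxyaryl epoxide.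

**Step 4**
Reactants: 8 syringaldehyde
Product: 9 4-(benzyloxy)-3,5-dimethoxybenzaldehyde
Conditions: BnBr, K2CO3, DMF, 60 °C
Reagents that add atoms: benzyl bromide, BrCc1ccccc1
Why: Williamson ether synthesis, with gentle heating to alkylate the phenoxide flanked by two methoxy groups.

**Step 5**
Reactants: 9 4-(benzyloxy)-3,5-dimethoxybenzaldehyde; 10 vinylmagnesium bromide
Product: 12 1-[4-(benzyloxy)-3,5-dimethoxyphenyl]prop-2-en-1-ol (racemic), via bromomagnesium alkoxide 11 (not isolated)
Conditions: THF, 0 °C; then aq. NH4Cl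
Reagents that add atoms: none
Why: Grignard 1,2-addition to the aryl aldehyde gives the vinyl carbinol as a racemate, which does not matter because the carbinol centre is oxidised in the next step.

**Step 6**
Reactants: 12 1-[4-(benzyloxy)-3,5-dimethoxyphenyl]prop-2-en-1-ol
Product: 13 1-[4-(benzyloxy)-3,5-dimethoxyphenyl]prop-2-en-1-one
Conditions: activated MnO2, CH2Cl2, rt; filtered, concentrated cold and used at once
Reagents that add atoms: none
Why: Oxidation of an allylic and benzylic alcohol with MnO2, a neutral heterogeneous oxidant that leaves the polymerisation-prone aryl vinyl ketone in a filtrate fit for direct use.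

**Step 7**
Reactants: 7 (2R,3R)-2-[4-(benzyloxy)-3-methoxyphenyl]-3-vinyloxirane; 13 1-[4-(benzyloxy)-3,5-dimethoxyphenyl]prop-2-en-1-one
Product: 16 (2S,3S,4S)-2-[4-(benzyloxy)-3-methoxyphenyl]-4-[4-(benzyloxy)-3,5-dimethoxybenzoyl]-3-vinyltetrahydrofuran, via π-allylpalladium alkoxide 14 (not isolated), via palladium-bound enolate 15 (not isolated)
Conditions: Pd2(dba)3·CHCl3 (2.5 mol%), PPh3 (12 mol%), THF, 0 °C → rt, 13 (1.3 equiv) added over 1 h; then DBU (10 mol%), rt
Reagents that add atoms: none
Why: Zerovalent palladium ionises the allylic C3–O bond of 7 with inversion and leaves the benzylic C2–O bond untouched, giving the π-allylpalladium alkoxide 14; the alkoxide adds to the unsubstituted β-carbon of enone 13 (O1–C5) and the enolate 15 so formed attacks the inner allyl carbon anti to palladium (C3–C4), which releases the catalyst. The closest known reaction type is the palladium-catalysed (3+2) cycloaddition of vinyl epoxides with enones and with doubly activated alkenes through zwitterionic π-allyl intermediates. The tetrahydrofuran closes by a 5-exo allylic alkylation, preferred over the seven-membered alternative at the outer terminus, and this leaves the vinyl group (masked C9) outside the ring. C2 is carried in from 7; C3 results from two inversions (net retention) on the trans epoxide, and since the π-allyl faces interconvert by π–σ–π and the oxa-Michael addition is reversible, both channels are expected to drain into the ring with aryl and vinyl trans; C4 is enolisable and is brought trans to the vinyl group by the DBU equilibration. The step needs the alkoxide to be trapped by the enone faster than it isomerises by hydride shift or starts enone oligomerisation, and this is served by the unhindered, strongly electrophilic vinyl ketone, kept at low stationary concentration by slow addition, and by the reversibility of the ionisation.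

**Step 8**
Reactants: 16 (2S,3S,4S)-2-[4-(benzyloxy)-3-methoxyphenyl]-4-[4-(benzyloxy)-3,5-dimethoxybenzoyl]-3-vinyltetrahydrofuran
Product: 18 (2S,3S,4S)-2-[4-(benzyloxy)-3-methoxyphenyl]-4-[4-(benzyloxy)-3,5-dimethoxybenzoyl]tetrahydrofuran-3-carbaldehyde, via vicinal diol 17 (not isolated)
Conditions: OsO4 (2 mol%), NaIO4, 2,6-lutidine, dioxane/H2O (3:1), rt
Reagents that add atoms: osmium tetroxide, O=[Os](=O)(=O)=O; sodium periodate, [Na+].[O-]I(=O)(=O)=O
Why: Lemieux–Johnson oxidation, in which OsO4 dihydroxylates the only alkene to diol 17 and NaIO4 cleaves it to the aldehyde, 2,6-lutidine suppressing over-oxidation, while C3 (now α to the aldehyde) can only epimerise towards the all-trans arrangement it already has.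

**Step 9**
Reactants: 18 (2S,3S,4S)-2-[4-(benzyloxy)-3-methoxyphenyl]-4-[4-(benzyloxy)-3,5-dimethoxybenzoyl]tetrahydrofuran-3-carbaldehyde
Product: 19 (2S,3R,4S)-2-[4-(benzyloxy)-3-methoxyphenyl]-4-[4-(benzyloxy)-3,5-dimethoxybenzoyl]-3-(hydroxymethyl)tetrahydrofuran
Conditions: NaBH4 (1 equiv), EtOH/CH2Cl2 (3:7), −78 °C
Reagents that add atoms: none
Why: Chemoselective borohydride reduction, since at −78 °C NaBH4 should reduce the aldehyde far faster than the hindered, electron-rich p-alkoxyaryl ketone, and the trans relationship of C3 and C4 keeps the product from closing to a bicyclic hemiketal.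

**Step 10**
Reactants: 19 (2S,3R,4S)-2-[4-(benzyloxy)-3-methoxyphenyl]-4-[4-(benzyloxy)-3,5-dimethoxybenzoyl]-3-(hydroxymethyl)tetrahydrofuran
Product: 20 (2S,3R,4S)-2-(4-hydroxy-3-methoxyphenyl)-4-(4-hydroxy-3,5-dimethoxybenzoyl)-3-(hydroxymethyl)tetrahydrofuran (CNP0169680.1)
Conditions: H2 (1 atm), Pd/C (10%), EtOAc, rt; stopped when both benzyl groups are gone
Reagents that add atoms: none
Why: Catalytic hydrogenolysis of the two aryl benzyl ethers, which under neutral conditions at 1 atm should be cleaved well before the benzylic C2–O1 bond of the ring or the electron-rich aryl ketone is touched.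

**Compound list**

1 | vanillin | COc1cc(C=O)ccc1O | starting material
2 | 4-(benzyloxy)-3-methoxybenzaldehyde | COc1cc(C=O)ccc1OCc1ccccc1 | intermediate
3 | diethyl allylphosphonate | C=CCP(=O)(OCC)OCC | starting material
4 | diethyl (1-lithioprop-2-en-1-yl)phosphonate (lithiated allylphosphonate, not isolated) | [Li]C(C=C)P(=O)(OCC)OCC | intermediate
5 | lithium 1-[4-(benzyloxy)-3-methoxyphenyl]-2-(diethoxyphosphoryl)but-3-en-1-olate (diastereomer mixture, not isolated) | [Li+].[O-]C(c1ccc(OCc2ccccc2)c(OC)c1)C(C=C)P(=O)(OCC)OCC | intermediate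
6 | (E)-1-[4-(benzyloxy)-3-methoxyphenyl]buta-1,3-diene | COc1cc(/C=C/C=C)ccc1OCc1ccccc1 | intermediate
7 | (2R,3R)-2-[4-(benzyloxy)-3-methoxyphenyl]-3-vinyloxirane | COc1cc([C@H]2O[C@@H]2C=C)ccc1OCc1ccccc1 | intermediate
8 | syringaldehyde | COc1cc(C=O)cc(OC)c1O | starting material
9 | 4-(benzyloxy)-3,5-dimethoxybenzaldehyde | COc1cc(C=O)cc(OC)c1OCc1ccccc1 | intermediate
10 | vinylmagnesium bromide | C=C[Mg]Br | starting material
11 | bromomagnesium 1-[4-(benzyloxy)-3,5-dimethoxyphenyl]prop-2-en-1-olate (not isolated) | C=CC(O[Mg]Br)c1cc(OC)c(OCc2ccccc2)c(OC)c1 | intermediate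
12 | 1-[4-(benzyloxy)-3,5-dimethoxyphenyl]prop-2-en-1-ol (racemic) | C=CC(O)c1cc(OC)c(OCc2ccccc2)c(OC)c1 | intermediate
13 | 1-[4-(benzyloxy)-3,5-dimethoxyphenyl]prop-2-en-1-one | C=CC(=O)c1cc(OC)c(OCc2ccccc2)c(OC)c1 | intermediate
14 | (S,E)-1-[4-(benzyloxy)-3-methoxyphenyl]but-2-en-1-olate bound to cationic allylpalladium (η1 form, ligands omitted, not isolated) | COc1cc([C@@H]([O-])/C=C/C[Pd+])ccc1OCc1ccccc1 | intermediate
15 | enolate formed from 14 by O-addition to 13, bound to cationic allylpalladium (η1 form, ligands omitted, not isolated) | COc1cc([C@@H](OCC=C([O-])c2cc(OC)c(OCc3ccccc3)c(OC)c2)/C=C/C[Pd+])ccc1OCc1ccccc1 | intermediate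
16 | (2S,3S,4S)-2-[4-(benzyloxy)-3-methoxyphenyl]-4-[4-(benzyloxy)-3,5-dimethoxybenzoyl]-3-vinyltetrahydrofuran | COc1cc([C@H]2OC[C@@H](C(=O)c3cc(OC)c(OCc4ccccc4)c(OC)c3)[C@@H]2C=C)ccc1OCc1ccccc1 | intermediate
17 | (2S,3R,4S)-2-[4-(benzyloxy)-3-methoxyphenyl]-4-[4-(benzyloxy)-3,5-dimethoxybenzoyl]-3-(1,2-dihydroxyethyl)tetrahydrofuran (carbinol epimers, not isolated) | COc1cc([C@H]2OC[C@@H](C(=O)c3cc(OC)c(OCc4ccccc4)c(OC)c3)[C@@H]2C(O)CO)ccc1OCc1ccccc1 | intermediate
18 | (2S,3S,4S)-2-[4-(benzyloxy)-3-methoxyphenyl]-4-[4-(benzyloxy)-3,5-dimethoxybenzoyl]tetrahydrofuran-3-carbaldehyde | COc1cc([C@H]2OC[C@@H](C(=O)c3cc(OC)c(OCc4ccccc4)c(OC)c3)[C@@H]2C=O)ccc1OCc1ccccc1 | intermediate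
19 | (2S,3R,4S)-2-[4-(benzyloxy)-3-methoxyphenyl]-4-[4-(benzyloxy)-3,5-dimethoxybenzoyl]-3-(hydroxymethyl)tetrahydrofuran | COc1cc([C@H]2OC[C@@H](C(=O)c3cc(OC)c(OCc4ccccc4)c(OC)c3)[C@@H]2CO)ccc1OCc1ccccc1 | intermediate
20 | (2S,3R,4S)-2-(4-hydroxy-3-methoxyphenyl)-4-(4-hydroxy-3,5-dimethoxybenzoyl)-3-(hydroxymethyl)tetrahydrofuran, i.e. [(3S,4R,5S)-4-(hydroxymethyl)-5-(4-hydroxy-3-methoxyphenyl)oxolan-3-yl](4-hydroxy-3,5-dimethoxyphenyl)methanone | COc1cc([C@H]2OC[C@@H](C(=O)c3cc(OC)c(O)c(OC)c3)[C@@H]2CO)ccc1O | target

**Step count**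

Total steps: 10. Longest linear sequence: 7 (steps 1–3, or 4–6, followed by steps 7–10).

**Steps most likely to fail**

Step 7. The π-allylpalladium alkoxide may be lost to hydride shift (isomerisation to an aryl ketone), may start anionic oligomerisation of the enone before the enolate closes the ring, or the closure may not keep pace with reversal of the oxa-Michael addition. The fallback leaves the palladium chemistry and builds the same substitution pattern by a conjugate addition–aldol sequence on a chiral butenolide. It sets out from aldehydes 9 and 2 and rejoins the route at 19.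
- Aldehyde 9 is converted with propane-1,3-dithiol and BF3·OEt2 (CH2Cl2, 0 °C) into 2-[4-(benzyloxy)-3,5-dimethoxyphenyl]-1,3-dithiane F1.
- Its 2-lithio derivative (n-BuLi, THF, −78 °C) adds to commercial (5R)-5-(l-menthyloxy)furan-2(5H)-one anti to the menthyloxy group. The lactone enolate is trapped with 2 anti to the new substituent, giving the (3S,4R,5R)-configured aldol lactone F2 as a mixture of carbinol epimers (that centre is reset later).
- LiAlH4 (THF, 0 °C) reduces the lactone and the masked aldehyde with loss of menthol and gives the (2R,3R)-configured triol F3.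
- Catalytic camphorsulfonic acid in CH2Cl2 ionises the p-alkoxybenzylic alcohol, and the C5 hydroxyl closes the ring trans to the C3 substituent, giving the (2S,3R,4R) dithiane-protected tetrahydrofuran F4.
- MeI and CaCO3 in aqueous MeCN unmask the (2S,3R,4R) keto alcohol F5, the C4 epimer of 19, and DBU in THF equilibrates C4 to the all-trans compound 19.
- In this detour C3 is fixed by the acetal centre of the butenolide, C2 by the thermodynamically controlled ring closure and C4 by the final equilibration.

Step 3. The dioxirane may attack the terminal alkene or react with insufficient facial selectivity, and the electron-rich benzylic epoxide may open or rearrange during isolation. The fallback installs the epoxide oxygen while the styrenyl alkene is the only one present. It sets out from 2 and returns at 7.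
- Wittig reaction of 2 with Ph3P=CHCHO (toluene, 80 °C) gives (E)-3-[4-(benzyloxy)-3-methoxyphenyl]prop-2-enal F6.
- Iminium-catalysed epoxidation with aqueous H2O2 and a diarylprolinol trimethylsilyl ether in CH2Cl2 gives (2S,3R)-3-[4-(benzyloxy)-3-methoxyphenyl]oxirane-2-carbaldehyde F7. The catalyst antipode is the one that delivers oxygen to the Si face of the β-carbon, expected to be the (S)-configured catalyst.
- Wittig methylenation with Ph3P=CH2 (from Ph3PCH3Br and KHMDS, THF, −78 °C → 0 °C) gives 7, isolated from the basic mixture by filtration through basic alumina.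

Step 10. Over-reduction may set in before both benzyl ethers are gone: hydrogenolysis of the benzylic C2–O1 bond (ring opening) or reduction of the aryl ketone. The fallback replaces hydrogenolysis by Lewis-acid debenzylation with a cation scavenger. It sets out from 19 and ends at 20: BCl3 and pentamethylbenzene in CH2Cl2 at −78 °C cleave the two aryl benzyl ethers, which are activated by the neighbouring methoxy groups, and the reaction is quenched cold with MeOH before the ring ether can ionise. This detour forms no compound outside the list (F0).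

**Further compounds**

F1 | step 7 | 2-[4-(benzyloxy)-3,5-dimethoxyphenyl]-1,3-dithiane | COc1cc(C2SCCCS2)cc(OC)c1OCc1ccccc1
F2 | step 7 | (3S,4R,5R)-3-{[4-(benzyloxy)-3-methoxyphenyl](hydroxy)methyl}-4-{2-[4-(benzyloxy)-3,5-dimethoxyphenyl]-1,3-dithian-2-yl}-5-[(1R,2S,5R)-menthyloxy]oxolan-2-one (aldol lactone, carbinol epimers) | O=C1O[C@@H](O[C@@H]2C[C@H](C)CC[C@H]2C(C)C)[C@H](C2(c3cc(OC)c(OCc4ccccc4)c(OC)c3)SCCCS2)[C@H]1C(O)c1ccc(OCc2ccccc2)c(OC)c1
F3 | step 7 | (2R,3R)-2-{[4-(benzyloxy)-3-methoxyphenyl](hydroxy)methyl}-3-{2-[4-(benzyloxy)-3,5-dimethoxyphenyl]-1,3-dithian-2-yl}butane-1,4-diol (triol, carbinol epimers) | OC[C@H](C(O)c1ccc(OCc2ccccc2)c(OC)c1)[C@H](CO)C1(c2cc(OC)c(OCc3ccccc3)c(OC)c2)SCCCS1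
F4 | step 7 | (2S,3R,4R)-2-[4-(benzyloxy)-3-methoxyphenyl]-4-{2-[4-(benzyloxy)-3,5-dimethoxyphenyl]-1,3-dithian-2-yl}-3-(hydroxymethyl)tetrahydrofuran | COc1cc([C@H]2OC[C@H](C3(c4cc(OC)c(OCc5ccccc5)c(OC)c4)SCCCS3)[C@@H]2CO)ccc1OCc1ccccc1
F5 | step 7 | (2S,3R,4R)-2-[4-(benzyloxy)-3-methoxyphenyl]-4-[4-(benzyloxy)-3,5-dimethoxybenzoyl]-3-(hydroxymethyl)tetrahydrofuran (C4 epimer of 19) | COc1cc([C@H]2OC[C@H](C(=O)c3cc(OC)c(OCc4ccccc4)c(OC)c3)[C@@H]2CO)ccc1OCc1ccccc1
F6 | step 3 | (E)-3-[4-(benzyloxy)-3-methoxyphenyl]prop-2-enal | COc1cc(/C=C/C=O)ccc1OCc1ccccc1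
F7 | step 3 | (2S,3R)-3-[4-(benzyloxy)-3-methoxyphenyl]oxirane-2-carbaldehyde | COc1cc([C@H]2O[C@@H]2C=O)ccc1OCc1ccccc1
F0 | step 10 | none | none
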